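**Retrosynthetic overview**
- The target is opened at its two aryl ester C–O bonds and its Si–O bonds: a silylene-bridged terphenyl diol plus a (2Z,4S,5S)-4,5-epoxyhex-2-enoyl donor (oxirane by Sharpless epoxidation of (E)-crotyl alcohol, Z-alkene by Still–Gennari olefination).
- The silylene diol comes from the symmetric terphenyl tetraol by bridging one ortho-hydroxyl pair; the tetraol comes from a 2,5-dihydroxy-3,6-diaryl-1,4-benzoquinone by reduction.
- The quinone is cut twice between an aryl-bearing ring carbon and the neighbouring oxygenated carbon, giving two identical arylpyruvate S-ethyl thioesters that are joined head to tail by a double Claisen condensation.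
- Feature used: in the central ring C1'–C6', the two carbons carrying the 4-hydroxyphenyl rings (C1', C4') are para, and each lies between two O-bearing carbons (C2'/C6' and C3'/C5'). The ring is therefore two Ar–C–C(O)–C(O) three-carbon units, benzylic carbon of one bonded to the terminal oxygenated carbon of the other.
- Ring order: the outer benzene rings are bought; the central ring is the only carbocycle formed (key step); the two oxiranes are made separately and attached late.

Key step: step 3

Remark: the acyl groups are read from the SMILES as (2Z,4S,5S)-4,5-epoxyhex-2-enoyl (trans-oxirane); geometrically pure (E)-but-2-en-1-ol is taken as commercially available.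
Remark: because two chains are attached, the minor enantiomer of the chain should end up mainly in a heterochiral diastereomer of 22, to be removed by chromatography at that stage.
Remark: arylpyruvates 1, 4 and 6 exist largely as enols; they are drawn as keto forms.

**Route**

Step 1
Reactants: 1 4-hydroxyphenylpyruvic acid; 2 triisopropylsilyl chloride
Product: 4 2-oxo-3-[4-(triisopropylsilyloxy)phenyl]propanoic acid, via bis-silylated silyl ester 3 (not isolated)
Conditions: iPr3SiCl (2.3 equiv), imidazole (5 equiv), DMF, 0 to 23 °C; then THF/1 M HCl (aq), 23 °C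
Reagents that add atoms: triisopropylsilyl chloride (2), CC(C)[Si](Cl)(C(C)C)C(C)C
Why: Chlorosilane/imidazole silylation of the phenol and the carboxyl group, after which the acyl silyl ester (and any enol silyl ether) should be hydrolysed by dilute aqueous acid while the aryl TIPS ether is stable.

Step 2
Reactants: 4 2-oxo-3-[4-(triisopropylsilyloxy)phenyl]propanoic acid; 5 ethanethiol
Product: 6 S-ethyl 2-oxo-3-[4-(triisopropylsilyloxy)phenyl]propanethioate
Conditions: EtSH (3 equiv), DCC (1.1 equiv), DMAP (0.05 equiv), CH2Cl2, −20 to 0 °C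
Reagents that add atoms: ethanethiol (5), CCS
Why: Steglich-type carbodiimide thioesterification, in which the O-acylisourea of the α-keto acid is captured by the thiol at low temperature with only a trace of DMAP, so that base-induced aldol self-condensation of the arylpyruvate is avoided.

Step 3
Reactants: 6 S-ethyl 2-oxo-3-[4-(triisopropylsilyloxy)phenyl]propanethioate (two molecules)
Product: 9 2,5-dihydroxy-3,6-bis[4-(triisopropylsilyloxy)phenyl]-1,4-benzoquinone, via open-chain trioxo thioester dimer 7 (not isolated), via cyclohexanetetraone 8 (not isolated)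
Conditions: 6 added dropwise to LiN(SiMe3)2 (1.1 equiv per 6), THF, −78 °C; MgBr2·OEt2 (0.55 equiv per 6), −78 to 45 °C, argon; then 1 M HCl (aq), 0 °C
Reagents that add atoms: none
Why: Proposed new method: inverse addition to the amide base converts every molecule of 6 into its enolate, so that no free ketone is left for aldol addition and the thioester carbon is the only electrophile; within a magnesium chelate of two enolates the benzylic carbon of one unit should acylate the thioester carbon of the other with loss of ethanethiolate (intermolecular Claisen condensation, as in magnesium-mediated C-acylations of thioester and malonate enolates), giving open dimer 7. The second C–C bond closes the central ring by the matching intramolecular Claisen (Dieckmann-type) reaction, a 6-(enolendo)-exo-trig acyl substitution of the remaining benzylic enolate at the remaining thioester, to give tetraketone 8. Compound 8 is a tautomer of dihydroxyquinone 9, so the oxidation level does not change, and the doubly deprotonated vinylogous-acid form of 9, far more acidic than ethanethiol, is the thermodynamic sink that makes both acyl substitutions irreversible. No stereocentre is formed. The step needs C-acylation to win over aldol dimerisation with lactonisation and over O-acylation; this is to be secured by complete pre-enolisation, by the thiolate leaving group on an α-keto-activated acyl carbon, by magnesium binding the enolate oxygens, and by the reversibility of O-acyl intermediates in the presence of thiolate. The closest known reactions are the Claisen and Dieckmann condensations and the enzymatic dimerisation of thioester-bound 4-hydroxyphenylpyruvate to the terphenylquinone.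

Step 4
Reactants: 9 2,5-dihydroxy-3,6-bis[4-(triisopropylsilyloxy)phenyl]-1,4-benzoquinone
Product: 10 4,4''-bis(triisopropylsilyloxy)-[1,1':4',1''-terphenyl]-2',3',5',6'-tetraol
Conditions: Na2S2O4 (excess), degassed EtOAc/H2O, 23 °C, argon; crude product used at once
Reagents that add atoms: none
Why: Dithionite reduction of a quinone to its hydroquinone, with the electron-rich tetraol kept under argon because it re-oxidises in air.

Step 5
Reactants: 10 4,4''-bis(triisopropylsilyloxy)-[1,1':4',1''-terphenyl]-2',3',5',6'-tetraol; 11 di-tert-butylsilyl bis(trifluoromethanesulfonate)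
Product: 12 2,2-di-tert-butyl-4,7-bis[4-(triisopropylsilyloxy)phenyl]-1,3,2-benzodioxasilole-5,6-diol
Conditions: tBu2Si(OTf)2 (0.9 equiv, slow addition), 2,6-lutidine (3 equiv), CH2Cl2, −78 to 0 °C, argon; chromatography with degassed solvents
Reagents that add atoms: di-tert-butylsilyl bis(trifluoromethanesulfonate) (11), CC(C)(C)[Si](OS(=O)(=O)C(F)(F)F)(OS(=O)(=O)C(F)(F)F)C(C)(C)C
Why: Di-tert-butylsilylene formation on a catechol unit with the bis-triflate and a pyridine base is standard; as all four hydroxyls of 10 are equivalent and one silicon can only span an ortho pair, the only issue is mono- versus bis-silylenation, to be limited by slow addition of a deficit of reagent at low temperature, with unreacted 10 recovered (as 9 after aerial oxidation) and recycled.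

Step 6
Reactants: 13 (E)-but-2-en-1-ol; 14 tert-butyl hydroperoxide
Product: 15 (2S,3S)-2,3-epoxybutan-1-ol [(2S,3S)-3-methyloxiran-2-yl]methanol
Conditions: Ti(OiPr)4 (10 mol %), L-(+)-diisopropyl tartrate (12 mol %), tBuOOH (2 equiv, in isooctane), 4 Å molecular sieves, CH2Cl2, −20 °C; non-aqueous work-up, distillation
Reagents that add atoms: tert-butyl hydroperoxide (14), CC(C)(C)OO
Why: Sharpless asymmetric epoxidation, in which the L-(+)-tartrate titanium complex delivers oxygen to the alkene face that gives the (2S,3S)-epoxy alcohol, the trans relationship following from the E-alkene; both stereocentres of the side chain are set here.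

Step 7
Reactants: 15 (2S,3S)-2,3-epoxybutan-1-ol
Product: 16 (2R,3S)-3-methyloxirane-2-carbaldehyde
Conditions: Dess–Martin periodinane (1.2 equiv), NaHCO3 (4 equiv), CH2Cl2, 0 to 23 °C; pentane, filtration through Celite; solution used directly
Reagents that add atoms: none
Why: Dess–Martin oxidation of a primary alcohol under buffered non-aqueous conditions leaves the oxirane intact and its C–H is not enolised, so both stereocentres are kept (the descriptor at C2 changes only by priority); the volatile aldehyde is not taken to dryness.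

Step 8
Reactants: 16 (2R,3S)-3-methyloxirane-2-carbaldehyde; 17 methyl [bis(2,2,2-trifluoroethoxy)phosphoryl]acetate
Product: 18 methyl (2Z)-3-[(2S,3S)-3-methyloxiran-2-yl]prop-2-enoate [methyl (2Z,4S,5S)-4,5-epoxyhex-2-enoate]
Conditions: KN(SiMe3)2 (1.05 equiv), 18-crown-6 (3 equiv), THF, −78 °C
Reagents that add atoms: methyl [bis(2,2,2-trifluoroethoxy)phosphoryl]acetate (17), COC(=O)CP(=O)(OCC(F)(F)F)OCC(F)(F)F
Why: Still–Gennari variant of the Horner–Wadsworth–Emmons olefination, in which the trifluoroethyl phosphonate with a crown-ether-separated potassium ion eliminates rapidly from the kinetic adduct and should give the Z-enoate without touching the oxirane stereocentres.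

Step 9
Reactants: 18 methyl (2Z,4S,5S)-4,5-epoxyhex-2-enoate; 19 potassium trimethylsilanolate
Product: 20 potassium (2Z,4S,5S)-4,5-epoxyhex-2-enoate
Conditions: KOSiMe3 (1.05 equiv), Et2O, 0 to 23 °C; salt collected by filtration under argon
Reagents that add atoms: potassium trimethylsilanolate (19), C[Si](C)(C)[O-].[K+]
Why: Anhydrous cleavage of a methyl ester by silanolate (Laganis–Chenard conditions) gives the carboxylate salt directly, so that the free Z-epoxy acid, which is prone to acid-promoted lactonisation onto the oxirane, is never handled.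

Step 10
Reactants: 12 2,2-di-tert-butyl-4,7-bis[4-(triisopropylsilyloxy)phenyl]-1,3,2-benzodioxasilole-5,6-diol; 20 potassium (2Z,4S,5S)-4,5-epoxyhex-2-enoate (two molecules incorporated)
Product: 22 2,2-di-tert-butyl-4,7-bis[4-(triisopropylsilyloxy)phenyl]-1,3,2-benzodioxasilole-5,6-diyl bis[(2Z)-3-[(2S,3S)-3-methyloxiran-2-yl]prop-2-enoate], via mixed trichlorobenzoic anhydride 21 (not isolated)
Conditions: 20 (3 equiv), 2,4,6-Cl3C6H2COCl (3 equiv), THF, 0 to 23 °C; then 12, Et3N (4 equiv), DMAP (0.2 equiv), toluene, 0 to 23 °C, argon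
Reagents that add atoms: potassium (2Z,4S,5S)-4,5-epoxyhex-2-enoate (20), C[C@@H]1O[C@H]1/C=C\C(=O)[O-].[K+]; 2,4,6-trichlorobenzoyl chloride, O=C(Cl)c1c(Cl)cc(Cl)cc1Cl (its atoms stay only in intermediate 21)
Why: Yamaguchi esterification, in which the mixed anhydride is attacked at the less hindered enoyl carbonyl by the two phenolic hydroxyls; low temperature and little DMAP are meant to suppress Z-to-E isomerisation, and the oxirane stereocentres are not involved.

Step 11
Reactants: 22 silylene-protected bis-ester
Product: 23 4,4'',5',6'-tetrahydroxy-[1,1':4',1''-terphenyl]-2',3'-diyl bis[(2Z)-3-[(2S,3S)-3-methyloxiran-2-yl]prop-2-enoate] (target)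
Conditions: Bu4NF (5 equiv), AcOH (5 equiv), THF, 0 °C, argon
Reagents that add atoms: none
Why: Fluoride cleavage of the Si–O(aryl) bonds removes both TIPS ethers and the silylene in one operation, while acetic acid buffering keeps the liberated phenoxides protonated so that the aryl enoates, the Z-alkenes and the oxiranes should survive; acyl migration is excluded because the freed hydroxyls are not adjacent to the ester oxygens.

**Compound list**
1 | 4-hydroxyphenylpyruvic acid | O=C(O)C(=O)Cc1ccc(O)cc1 | starting material
2 | triisopropylsilyl chloride | CC(C)[Si](Cl)(C(C)C)C(C)C | starting material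
3 | triisopropylsilyl 2-oxo-3-[4-(triisopropylsilyloxy)phenyl]propanoate | CC(C)[Si](OC(=O)C(=O)Cc1ccc(O[Si](C(C)C)(C(C)C)C(C)C)cc1)(C(C)C)C(C)C | intermediate
4 | 2-oxo-3-[4-(triisopropylsilyloxy)phenyl]propanoic acid | O=C(O)C(=O)Cc1ccc(O[Si](C(C)C)(C(C)C)C(C)C)cc1 | intermediate
5 | ethanethiol | CCS | starting material
6 | S-ethyl 2-oxo-3-[4-(triisopropylsilyloxy)phenyl]propanethioate | CCSC(=O)C(=O)Cc1ccc(O[Si](C(C)C)(C(C)C)C(C)C)cc1 | intermediate
7 | S-ethyl 2,4,5-trioxo-3,6-bis[4-(triisopropylsilyloxy)phenyl]hexanethioate (present as enolate; C3 not configurationally defined) | CCSC(=O)C(=O)C(c1ccc(O[Si](C(C)C)(C(C)C)C(C)C)cc1)C(=O)C(=O)Cc1ccc(O[Si](C(C)C)(C(C)C)C(C)C)cc1 | intermediate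
8 | 3,6-bis[4-(triisopropylsilyloxy)phenyl]cyclohexane-1,2,4,5-tetraone (enolisable; no defined stereocentres) | O=C1C(=O)C(c2ccc(O[Si](C(C)C)(C(C)C)C(C)C)cc2)C(=O)C(=O)C1c1ccc(O[Si](C(C)C)(C(C)C)C(C)C)cc1 | intermediate
9 | 2,5-dihydroxy-3,6-bis[4-(triisopropylsilyloxy)phenyl]-1,4-benzoquinone | O=C1C(O)=C(c2ccc(O[Si](C(C)C)(C(C)C)C(C)C)cc2)C(=O)C(O)=C1c1ccc(O[Si](C(C)C)(C(C)C)C(C)C)cc1 | intermediate
10 | 4,4''-bis(triisopropylsilyloxy)-[1,1':4',1''-terphenyl]-2',3',5',6'-tetraol | Oc1c(O)c(-c2ccc(O[Si](C(C)C)(C(C)C)C(C)C)cc2)c(O)c(O)c1-c1ccc(O[Si](C(C)C)(C(C)C)C(C)C)cc1 | intermediate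
11 | di-tert-butylsilyl bis(trifluoromethanesulfonate) | CC(C)(C)[Si](OS(=O)(=O)C(F)(F)F)(OS(=O)(=O)C(F)(F)F)C(C)(C)C | starting material
12 | 2,2-di-tert-butyl-4,7-bis[4-(triisopropylsilyloxy)phenyl]-1,3,2-benzodioxasilole-5,6-diol | CC(C)(C)[Si]1(C(C)(C)C)Oc2c(O1)c(-c1ccc(O[Si](C(C)C)(C(C)C)C(C)C)cc1)c(O)c(O)c2-c1ccc(O[Si](C(C)C)(C(C)C)C(C)C)cc1 | intermediate
13 | (E)-but-2-en-1-ol | C/C=C/CO | starting material
14 | tert-butyl hydroperoxide | CC(C)(C)OO | starting material
15 | (2S,3S)-2,3-epoxybutan-1-ol | C[C@@H]1O[C@H]1CO | intermediate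
16 | (2R,3S)-3-methyloxirane-2-carbaldehyde | C[C@@H]1O[C@H]1C=O | intermediate
17 | methyl [bis(2,2,2-trifluoroethoxy)phosphoryl]acetate | COC(=O)CP(=O)(OCC(F)(F)F)OCC(F)(F)F | starting material
18 | methyl (2Z,4S,5S)-4,5-epoxyhex-2-enoate | C[C@@H]1O[C@H]1/C=C\C(=O)OC | intermediate
19 | potassium trimethylsilanolate | C[Si](C)(C)[O-].[K+] | starting material
20 | potassium (2Z,4S,5S)-4,5-epoxyhex-2-enoate | C[C@@H]1O[C@H]1/C=C\C(=O)[O-].[K+] | intermediate
21 | (2Z,4S,5S)-4,5-epoxyhex-2-enoic 2,4,6-trichlorobenzoic anhydride | C[C@@H]1O[C@H]1/C=C\C(=O)OC(=O)c1c(Cl)cc(Cl)cc1Cl | intermediate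
22 | 2,2-di-tert-butyl-4,7-bis[4-(triisopropylsilyloxy)phenyl]-1,3,2-benzodioxasilole-5,6-diyl bis[(2Z)-3-[(2S,3S)-3-methyloxiran-2-yl]prop-2-enoate] | CC(C)(C)[Si]1(C(C)(C)C)Oc2c(O1)c(-c1ccc(O[Si](C(C)C)(C(C)C)C(C)C)cc1)c(OC(=O)/C=C\[C@@H]1O[C@H]1C)c(OC(=O)/C=C\[C@@H]1O[C@H]1C)c2-c1ccc(O[Si](C(C)C)(C(C)C)C(C)C)cc1 | intermediate
23 | 4,4'',5',6'-tetrahydroxy-[1,1':4',1''-terphenyl]-2',3'-diyl bis[(2Z)-3-[(2S,3S)-3-methyloxiran-2-yl]prop-2-enoate] | C[C@@H]1O[C@H]1/C=C\C(=O)Oc1c(OC(=O)/C=C\[C@@H]2O[C@H]2C)c(-c2ccc(O)cc2)c(O)c(O)c1-c1ccc(O)cc1 | target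

**Step count**
Total: 11 steps. Longest linear sequence: 7 steps (1, 2, 3, 4, 5, 10, 11); the side chain (steps 6–9) joins at step 10.

**Steps most likely to fail**

Step 3 (proposed new method). Aldol addition followed by lactonisation, or O-acylation, may outrun the C-acylation, or the enolate–enolate Claisen may be too slow and the thioester may decompose on warming. The fallback uses known chemistry, sets out from triisopropylsilyl chloride 2 and returns at quinone 9. Commercial 4-hydroxyphenylboronic acid pinacol ester is silylated with 2 and imidazole to triisopropyl[4-(4,4,5,5-tetramethyl-1,3,2-dioxaborolan-2-yl)phenoxy]silane F1. Commercial bromanil is treated with NaOMe in methanol to give 2,5-dibromo-3,6-dimethoxy-1,4-benzoquinone F2. Double Suzuki–Miyaura coupling of F2 with F1 (Pd(PPh3)4, a zerovalent palladium catalyst, K3PO4, dioxane, 90 °C) should give 2,5-dimethoxy-3,6-bis[4-(triisopropylsilyloxy)phenyl]-1,4-benzoquinone F3. Its two vinylogous methyl esters are then hydrolysed with LiOH in aqueous THF at 0 to 23 °C and the mixture is acidified to give 9.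

Step 5. Silylenation may run on to the bis-silylene before the tetraol is consumed, giving a near-statistical distribution, and the electron-rich diol may re-oxidise during separation. The fallback sets out from quinone 9 and returns at 12, moving the silylenation to the quinone oxidation level. Quinone 9 has only two acidic hydroxyls and so can take up only one silicon. With tBu2Si(OTf)2 and 2,6-lutidine in CH2Cl2 at −78 °C, the first Si–O bond forms at an enolic hydroxyl and the adjacent carbonyl oxygen closes the ring. This captures the ortho-quinoid tautomer as 2,2-di-tert-butyl-4,7-bis[4-(triisopropylsilyloxy)phenyl]-1,3,2-benzodioxasilole-5,6-dione F4, which is reduced without aqueous contact (H2, Pd/C, EtOAc) to 12. This capture is reasoned by analogy with carbonyl O-silylation by silyl triflates and with the condensation of such quinones with 1,2-diamines through the same tautomer; it is not an established reaction.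

Step 10. The activated Z-enoyl donor may isomerise to the E-isomer under nucleophilic catalysis, the second acylation of the hindered catechol may stall, or the donor may lactonise onto its oxirane. The fallback sets out from diol 12 and returns at 22, forming the Z-alkenes after the ester bonds. Diol 12 is acylated with commercial [bis(2,2,2-trifluoroethoxy)phosphoryl]acetic acid (DCC, catalytic DMAP, CH2Cl2, 0 °C) to give 2,2-di-tert-butyl-4,7-bis[4-(triisopropylsilyloxy)phenyl]-1,3,2-benzodioxasilole-5,6-diyl bis{[bis(2,2,2-trifluoroethoxy)phosphoryl]acetate} F5. Twofold Still–Gennari olefination of F5 with aldehyde 16 (KN(SiMe3)2, 18-crown-6, THF, −78 °C) should then give 22. Steps 8 and 9 are then not needed.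

**Further compounds**
F1 | step 3 | triisopropyl[4-(4,4,5,5-tetramethyl-1,3,2-dioxaborolan-2-yl)phenoxy]silane | CC(C)[Si](Oc1ccc(B2OC(C)(C)C(C)(C)O2)cc1)(C(C)C)C(C)C
F2 | step 3 | 2,5-dibromo-3,6-dimethoxy-1,4-benzoquinone | COC1=C(Br)C(=O)C(OC)=C(Br)C1=O
F3 | step 3 | 2,5-dimethoxy-3,6-bis[4-(triisopropylsilyloxy)phenyl]-1,4-benzoquinone | COC1=C(c2ccc(O[Si](C(C)C)(C(C)C)C(C)C)cc2)C(=O)C(OC)=C(c2ccc(O[Si](C(C)C)(C(C)C)C(C)C)cc2)C1=O
F4 | step 5 | 2,2-di-tert-butyl-4,7-bis[4-(triisopropylsilyloxy)phenyl]-1,3,2-benzodioxasilole-5,6-dione | CC(C)(C)[Si]1(C(C)(C)C)OC2=C(c3ccc(O[Si](C(C)C)(C(C)C)C(C)C)cc3)C(=O)C(=O)C(c3ccc(O[Si](C(C)C)(C(C)C)C(C)C)cc3)=C2O1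
F5 | step 10 | 2,2-di-tert-butyl-4,7-bis[4-(triisopropylsilyloxy)phenyl]-1,3,2-benzodioxasilole-5,6-diyl bis{[bis(2,2,2-trifluoroethoxy)phosphoryl]acetate} | CC(C)(C)[Si]1(C(C)(C)C)Oc2c(O1)c(-c1ccc(O[Si](C(C)C)(C(C)C)C(C)C)cc1)c(OC(=O)CP(=O)(OCC(F)(F)F)OCC(F)(F)F)c(OC(=O)CP(=O)(OCC(F)(F)F)OCC(F)(F)F)c2-c1ccc(O[Si](C(C)C)(C(C)C)C(C)C)cc1
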